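**Retrosynthetic overview**
1. Target 7 ⇒ nitro-enamine 4: the C3–Br bond and the N1–C2 bond (pyrrole ring) are made in one operation by a brominative Leimgruber–Batcho cyclisation (the proposed new step).
2. Enamine 4 ⇒ o-nitrotoluene 3 + DMF dimethyl acetal, which supplies C2 of the indole.
3. Nitrotoluene 3 ⇒ phenol 2 (O-methylation) ⇒ 4-methyl-3-nitrophenol 1 (double ortho-bromination; these two Br become C5–Br and C7–Br).
4. Ring order: the benzene ring is bought and fully substituted first; the pyrrole ring is closed last.

Assumption: the target has no stereocentre, so the given SMILES is its only stereoisomer and no enantiocontrol is needed; simple reagents are given by name and SMILES in the steps, and only substrates, intermediates and products carry numbers.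

**Route**

Step 1
Reactants: 1 4-methyl-3-nitrophenol
Product: 2 2,6-dibromo-4-methyl-3-nitrophenol
Conditions: Br2 (2.2 equiv), AcOH, 20 to 50 °C
Reagents that add atoms: bromine, BrBr
Why: Electrophilic aromatic bromination in which the phenol OH directs to its two ortho positions (para is blocked by CH3 and the only other free position is meta to OH), as in the exhaustive bromination of nitrophenols.

Step 2
Reactants: 2 2,6-dibromo-4-methyl-3-nitrophenol
Product: 3 1,3-dibromo-2-methoxy-5-methyl-4-nitrobenzene
Conditions: MeI (1.5 equiv), K2CO3 (2 equiv), DMF, 40 °C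
Reagents that add atoms: iodomethane, CI
Why: Williamson ether synthesis (SN2 on MeI) by the acidic 2,6-dibromophenoxide, the only nucleophilic site in the molecule.

Step 3
Reactants: 3 1,3-dibromo-2-methoxy-5-methyl-4-nitrobenzene
Product: 4 (E)-2-(3,5-dibromo-4-methoxy-2-nitrophenyl)-N,N-dimethylethen-1-amine
Conditions: Me2NCH(OMe)2 (3 equiv), DMF, 110 °C, no added secondary amine
Reagents that add atoms: N,N-dimethylformamide dimethyl acetal, COC(OC)N(C)C
Why: First stage of the Leimgruber–Batcho indole synthesis, in which the CH3 ortho to NO2 (further acidified by two meta Br) is deprotonated by methoxide released from the acetal and condenses with the formamidinium ion to give the conjugated enamine in its thermodynamic E geometry.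

Step 4
Reactants: 4 (E)-2-(3,5-dibromo-4-methoxy-2-nitrophenyl)-N,N-dimethylethen-1-amine
Product: 7 3,5,7-tribromo-6-methoxy-1H-indole, via bromoenamine 5 (not isolated), via aminoaryl bromoenamine 6 (not isolated)
Conditions: NBS (1.0 equiv), THF, −78 °C; then B2(OH)4 (3.3 equiv), 4,4'-bipyridine (5 mol %), DMF, H2O, 20 °C; then AcOH, 40 °C
Reagents that add atoms: N-bromosuccinimide, O=C1CCC(=O)N1Br
Why: Proposed new method: a brominative Leimgruber–Batcho cyclisation in which the enamine β-carbon of 4 (the only nucleophilic site, since the arene is deactivated by NO2 and two Br) takes Br+ from NBS to give an α-bromoiminium ion that loses its benzylic proton to form bromoenamine 5 (its alkene geometry is irrelevant), the nitro group is then reduced under neutral metal-free conditions that spare C–Br bonds to give aniline 6, and acid-promoted attack of NH2 on the enamine/iminium carbon with loss of Me2NH and tautomerisation closes the pyrrole ring with Br already fixed at C3; the closest known reaction types are the Leimgruber–Batcho reductive cyclisation of unhalogenated nitro-enamines and the electrophilic α-halogenation of enamines, which have not been combined to make 3-haloindoles.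

**Compound list**
1 | 4-methyl-3-nitrophenol | Cc1ccc(O)cc1[N+](=O)[O-] | starting material
2 | 2,6-dibromo-4-methyl-3-nitrophenol | Cc1cc(Br)c(O)c(Br)c1[N+](=O)[O-] | intermediate
3 | 1,3-dibromo-2-methoxy-5-methyl-4-nitrobenzene | COc1c(Br)cc(C)c([N+](=O)[O-])c1Br | intermediate
4 | (E)-2-(3,5-dibromo-4-methoxy-2-nitrophenyl)-N,N-dimethylethen-1-amine | CN(C)/C=C/c1cc(Br)c(OC)c(Br)c1[N+](=O)[O-] | intermediate
5 | (Z)-2-bromo-2-(3,5-dibromo-4-methoxy-2-nitrophenyl)-N,N-dimethylethen-1-amine | CN(C)/C=C(\Br)c1cc(Br)c(OC)c(Br)c1[N+](=O)[O-] | intermediate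
6 | (Z)-2-(2-amino-3,5-dibromo-4-methoxyphenyl)-2-bromo-N,N-dimethylethen-1-amine | CN(C)/C=C(\Br)c1cc(Br)c(OC)c(Br)c1N | intermediate
7 | 3,5,7-tribromo-6-methoxy-1H-indole | COc1c(Br)cc2c(Br)c[nH]c2c1Br | target

**Total step count:** 4 steps.
**Longest linear sequence:** 4 steps (1 → 2 → 3 → 4 → 7).

**Three steps most likely to fail**

Step 4 (the proposed new step). The risks are reductive loss of the C3 bromine through the α-bromoiminium form, loss of HBr instead of Me2NH from the cyclic aminal, and incomplete reduction giving an N-hydroxyindole. The fallback uses known chemistry and sets out from 4. A standard Leimgruber–Batcho reductive cyclisation (Fe powder, AcOH, EtOH, 80 °C) gives 5,7-dibromo-6-methoxy-1H-indole F1. Electrophilic bromination at C3, the most nucleophilic position of the indole (NBS 1.0 equiv, DMF, 0 °C), then gives 7, where the fallback comes back to the route.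

Step 3. The nitro group is flanked by Br and CH3 and is twisted, so the methyl is less acidic than usual; methoxide may also displace the Br ortho to NO2. The fallback sets out from 3 and builds the side chain without carbanion chemistry at the methyl group.
- Radical benzylic bromination (NBS, azobisisobutyronitrile, PhCF3, 85 °C) gives 1,3-dibromo-5-(bromomethyl)-2-methoxy-4-nitrobenzene F2.
- Oxidation with N-methylmorpholine N-oxide (MeCN, 20 °C) gives 3,5-dibromo-4-methoxy-2-nitrobenzaldehyde F3.
- Wittig methoxymethylenation ((methoxymethyl)triphenylphosphonium chloride, KOtBu, THF, 0 °C) gives a mixture of 1,3-dibromo-2-methoxy-5-[(E)-2-methoxyethenyl]-4-nitrobenzene F4 and its geometric isomer 1,3-dibromo-2-methoxy-5-[(Z)-2-methoxyethenyl]-4-nitrobenzene F5.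
- Both isomers are hydrolysed (aqueous HCl, THF, 20 °C) to 2-(3,5-dibromo-4-methoxy-2-nitrophenyl)acetaldehyde F6.
- Condensation of the crude aldehyde with Me2NH (THF, 4 Å molecular sieves, 0 to 20 °C) gives enamine 4, where the fallback comes back to the route.

Step 1. The second bromination must go in between OH and NO2 on a ring deactivated by the nitro group, and may stall at the monobromide. The fallback sets out from 1 and installs both bromines under the direction of a free amino group, then restores the nitro group.
- O-Methylation (MeI, K2CO3, DMF) gives 4-methoxy-1-methyl-2-nitrobenzene F7.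
- Nitro reduction (Fe powder, NH4Cl, EtOH–H2O, 75 °C) gives 5-methoxy-2-methylaniline F8.
- Dibromination para and ortho to NH2, both positions also ortho to OMe (NBS 2.05 equiv, MeCN, 0 °C), gives 2,4-dibromo-3-methoxy-6-methylaniline F9.
- Oxidation of the hindered aniline to the nitroarene (3-chloroperbenzoic acid 4 equiv, 1,2-dichloroethane, 80 °C) gives 3, where the fallback comes back to the route, bypassing 2.

**Further compounds**
F1 | step 4 | 5,7-dibromo-6-methoxy-1H-indole | COc1c(Br)cc2cc[nH]c2c1Br
F2 | step 3 | 1,3-dibromo-5-(bromomethyl)-2-methoxy-4-nitrobenzene | COc1c(Br)cc(CBr)c([N+](=O)[O-])c1Br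
F3 | step 3 | 3,5-dibromo-4-methoxy-2-nitrobenzaldehyde | COc1c(Br)cc(C=O)c([N+](=O)[O-])c1Br
F4 | step 3 | 1,3-dibromo-2-methoxy-5-[(E)-2-methoxyethenyl]-4-nitrobenzene | CO/C=C/c1cc(Br)c(OC)c(Br)c1[N+](=O)[O-]
F5 | step 3 | 1,3-dibromo-2-methoxy-5-[(Z)-2-methoxyethenyl]-4-nitrobenzene | CO/C=C\c1cc(Br)c(OC)c(Br)c1[N+](=O)[O-]
F6 | step 3 | 2-(3,5-dibromo-4-methoxy-2-nitrophenyl)acetaldehyde | O=CCc1cc(Br)c(OC)c(Br)c1[N+](=O)[O-]
F7 | step 1 | 4-methoxy-1-methyl-2-nitrobenzene | COc1ccc(C)c([N+](=O)[O-])c1
F8 | step 1 | 5-methoxy-2-methylaniline | COc1ccc(C)c(N)c1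
F9 | step 1 | 2,4-dibromo-3-methoxy-6-methylaniline | Cc1cc(Br)c(OC)c(Br)c1N
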